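## Retrosynthetic overview

1. The target, (1R,3Z,7Z,9S,10R)-9-hydroxy-3,7-dimethyl-10-(propan-2-yl)cyclodeca-3,7-dien-1-yl 4-hydroxybenzoate, comes from its bis-silyl ether by desilylation. The ten-membered carbocycle is the only ring built (the arene is bought) and is closed late by ring-closing metathesis at C3=C4.
2. The acyclic triene ester comes from acylation at O–C1 of a homoallylic alcohol with 4-(silyloxy)benzoyl chloride (three steps from 4-hydroxybenzoic acid).
3. The C1–C2 bond comes from reagent-controlled methallylboration of an α-isopropyl-β-silyloxy aldehyde, which sets C1.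
4. The C9–C10 bond comes from an auxiliary-controlled syn aldol of an N-isovaleryl thiazolidinethione (two steps from D-phenylalaninol) with (2Z)-3-methylhepta-2,6-dienal, which sets C9 and C10. The enal takes two steps, and its Z alkene (future C7=C8) comes from carbocupration of propyne.

Assumption: the given SMILES is read as the name in line 1 (germacrane-type ring, both ring alkenes Z, all-syn C9/C10/C1 triad), and those ring locants are used below.

## Route

Step 1
Reactants: 1 (2R)-2-amino-3-phenylpropan-1-ol (D-phenylalaninol)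
Product: 3 (4R)-4-benzyl-1,3-thiazolidine-2-thione, via dithiocarbamate xanthate dipotassium salt 2 (not isolated)
Conditions: CS2 (5 equiv), KOH (aq, 2 M), reflux, 16 h
Reagents that add atoms: carbon disulfide, S=C=S
Why: Heterocyclisation with CS2: the amine gives the dithiocarbamate, the primary alcohol is activated as its xanthate and displaced intramolecularly by sulfur (5-exo-tet), which never touches the stereocentre, so the R configuration of 1 is kept.

Step 2
Reactants: 3 (4R)-4-benzyl-1,3-thiazolidine-2-thione, 4 3-methylbutanoyl chloride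
Product: 5 1-[(4R)-4-benzyl-2-sulfanylidene-1,3-thiazolidin-3-yl]-3-methylbutan-1-one
Conditions: Et3N, DMAP (cat.), CH2Cl2, 0 °C to rt
Reagents that add atoms: none
Why: N-acylation (nucleophilic acyl substitution) of the thiazolidinethione gives the thermodynamically preferred N-acyl imide needed for soft enolisation.

Step 3
Reactants: 6 but-3-en-1-ylmagnesium bromide, 7 propyne
Product: 10 (1Z)-1-iodo-2-methylhexa-1,5-diene, via but-3-enylcopper 8 (not isolated), via (Z)-2-methylhexa-1,5-dienylcopper 9 (not isolated)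
Conditions: CuBr·SMe2 (1 equiv), Et2O/SMe2, −45 °C; 7 (excess), −25 °C; I2, THF, −78 to 0 °C
Reagents that add atoms: iodine, II
Why: Normant carbocupration: the alkylcopper adds syn across propyne with copper on the terminal carbon, and iodinolysis with retention leaves iodine cis to the butenyl chain, i.e. the Z iodide.

Step 4
Reactants: 10 (1Z)-1-iodo-2-methylhexa-1,5-diene
Product: 12 (2Z)-3-methylhepta-2,6-dienal, via (Z)-2-methylhexa-1,5-dienyllithium 11 (not isolated)
Conditions: t-BuLi (2.1 equiv), Et2O, −78 °C; DMF, −78 to −20 °C; cold H2O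
Reagents that add atoms: N,N-dimethylformamide, CN(C)C=O
Why: Iodine–lithium exchange and DMF formylation both proceed with retention at the alkenyl carbon, so the Z geometry of 10 is carried into the enal, which is worked up cold and neutral to avoid Z-to-E isomerisation.

Step 5
Reactants: 5 1-[(4R)-4-benzyl-2-sulfanylidene-1,3-thiazolidin-3-yl]-3-methylbutan-1-one, 12 (2Z)-3-methylhepta-2,6-dienal
Product: 14 (2R,3S,4Z)-1-[(4R)-4-benzyl-2-sulfanylidene-1,3-thiazolidin-3-yl]-3-hydroxy-5-methyl-2-(propan-2-yl)nona-4,8-dien-1-one, via trichlorotitanium Z-enolate 13 (not isolated)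
Conditions: TiCl4 (1.05 equiv), i-Pr2NEt (1.1 equiv), NMP (2 equiv), CH2Cl2, 0 °C; 12, −78 °C, 2 h; H2O quench
Reagents that add atoms: none
Why: Crimmins titanium aldol in its non-chelated Evans-syn mode: the Z(O)-enolate adds through a Zimmerman–Traxler chair on the face away from the benzyl group, giving the 2,3-syn adduct with C2 R and C3 S (future C10 and C9), while the aldehyde alkene stays Z at −78 °C.

Step 6
Reactants: 14 (the aldol adduct)
Product: 15 (2R,3S,4Z)-1-[(4R)-4-benzyl-2-sulfanylidene-1,3-thiazolidin-3-yl]-3-{[tert-butyl(dimethyl)silyl]oxy}-5-methyl-2-(propan-2-yl)nona-4,8-dien-1-one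
Conditions: TBSOTf (1.3 equiv), 2,6-lutidine (2 equiv), CH2Cl2, 0 °C
Reagents that add atoms: tert-butyldimethylsilyl trifluoromethanesulfonate, CC(C)(C)[Si](C)(C)OS(=O)(=O)C(F)(F)F
Why: Silylation of the hindered allylic alcohol with the silyl triflate and a non-nucleophilic base protects the future C9 hydroxyl for the rest of the route without retro-aldol cleavage.

Step 7
Reactants: 15 (the silyl ether)
Product: 16 (2R,3S,4Z)-3-{[tert-butyl(dimethyl)silyl]oxy}-5-methyl-2-(propan-2-yl)nona-4,8-dienal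
Conditions: i-Bu2AlH (1.5 equiv), CH2Cl2, −78 °C; aq. potassium sodium tartrate
Reagents that add atoms: none
Why: Partial hydride reduction of the activated N-acyl thiazolidinethione gives a tetrahedral aluminium adduct that collapses only on work-up, so the aldehyde is not over-reduced and its α-stereocentre is not epimerised at −78 °C; auxiliary 3 is recovered.

Step 8
Reactants: 16 (the aldehyde), 17 (2-methylprop-2-en-1-yl)magnesium chloride, 18 (+)-B-methoxydiisopinocampheylborane [(+)-Ipc2BOMe, from (−)-α-pinene]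
Product: 20 (4R,5S,6S,7Z)-6-{[tert-butyl(dimethyl)silyl]oxy}-2,8-dimethyl-5-(propan-2-yl)dodeca-1,7,11-trien-4-ol, via B-methallyldiisopinocampheylborane 19 (not isolated)
Conditions: 18 + 17, Et2O, −78 °C to rt; 16, Et2O, −78 °C, 3 h; NaOH, H2O2, 0 °C to rt
Reagents that add atoms: none
Why: Brown methallylboration: the chair transition state of the (−)-α-pinene-derived borane delivers the methallyl group to the Re face of the aldehyde under reagent control, setting the new carbinol centre R (future C1, syn to the isopropyl group).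

Step 9
Reactants: 21 4-hydroxybenzoic acid
Product: 22 tert-butyl(dimethyl)silyl 4-{[tert-butyl(dimethyl)silyl]oxy}benzoate
Conditions: TBSCl (2.5 equiv), imidazole (5 equiv), DMF, rt
Reagents that add atoms: tert-butyl(chloro)dimethylsilane, CC(C)(C)[Si](C)(C)Cl
Why: Silylation of both acidic hydroxyls under Corey conditions (TBSCl/imidazole) gives the silyl ether silyl ester.

Step 10
Reactants: 22 (the bis-silyl compound)
Product: 23 4-{[tert-butyl(dimethyl)silyl]oxy}benzoic acid
Conditions: AcOH/THF/H2O (3:1:1), rt, 3 h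
Reagents that add atoms: none
Why: Selective hydrolysis: the silyl ester is far more labile to aqueous acetic acid than the aryl silyl ether, so only the carboxylic acid is released.

Step 11
Reactants: 23 (the acid)
Product: 24 4-{[tert-butyl(dimethyl)silyl]oxy}benzoyl chloride
Conditions: (COCl)2 (1.5 equiv), DMF (cat.), CH2Cl2, 0 °C to rt
Reagents that add atoms: oxalyl chloride, O=C(Cl)C(Cl)=O
Why: Acid chloride formation with oxalyl chloride under Vilsmeier (DMF) catalysis is mild enough to keep the aryl silyl ether.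

Step 12
Reactants: 20 (the homoallylic alcohol), 24 (the acid chloride)
Product: 25 (4R,5S,6S,7Z)-6-{[tert-butyl(dimethyl)silyl]oxy}-2,8-dimethyl-5-(propan-2-yl)dodeca-1,7,11-trien-4-yl 4-{[tert-butyl(dimethyl)silyl]oxy}benzoate
Conditions: Et3N (3 equiv), DMAP (0.5 equiv), CH2Cl2, 0 °C to rt
Reagents that add atoms: none
Why: DMAP-catalysed acylation (nucleophilic acyl substitution) of the only free hydroxyl by the acid chloride; the C–O bond of the carbinol is not broken, so the R configuration is retained.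

Step 13
Reactants: 25 (the triene ester)
Product: 26 (1R,3Z,7Z,9S,10S)-9-{[tert-butyl(dimethyl)silyl]oxy}-3,7-dimethyl-10-(propan-2-yl)cyclodeca-3,7-dien-1-yl 4-{[tert-butyl(dimethyl)silyl]oxy}benzoate
Conditions: second-generation Grubbs catalyst RuCl2(PCy3)(H2IMes)(=CHPh) (10 mol%), 1,4-benzoquinone (20 mol%), toluene (1 mM), 80 °C
Reagents that add atoms: none
Why: Ring-closing metathesis: the carbene loads on the monosubstituted vinyl group and closes onto the 1,1-disubstituted alkene with loss of ethylene at high dilution; the ten-membered ring takes the new trisubstituted alkene only as the ring-cis (Z) isomer, and the trisubstituted C7=C8 alkene and the three stereocentres are not touched.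

Step 14
Reactants: 26 (the bis-silyl macrocycle)
Product: 27 (1R,3Z,7Z,9S,10R)-9-hydroxy-3,7-dimethyl-10-(propan-2-yl)cyclodeca-3,7-dien-1-yl 4-hydroxybenzoate
Conditions: HF·pyridine, pyridine, THF, 0 °C to rt
Reagents that add atoms: none
Why: Fluoride-mediated desilylation under buffered, mildly acidic conditions removes the aryl and the allylic silyl ether without ester cleavage or 1,3-acyl migration (the C10 descriptor changes from S to R only through CIP priorities).

## Compound list

1 | (2R)-2-amino-3-phenylpropan-1-ol | N[C@H](Cc1ccccc1)CO | starting material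
2 | dipotassium N-dithiocarbamate O-xanthate of 1 (in situ) | [K+].[K+].[S-]C(=S)N[C@H](Cc1ccccc1)COC(=S)[S-] | intermediate
3 | (4R)-4-benzyl-1,3-thiazolidine-2-thione | S=C1N[C@H](Cc2ccccc2)CS1 | intermediate
4 | 3-methylbutanoyl chloride | CC(C)CC(Cl)=O | starting material
5 | 1-[(4R)-4-benzyl-2-sulfanylidene-1,3-thiazolidin-3-yl]-3-methylbutan-1-one | CC(C)CC(=O)N1C(=S)SC[C@H]1Cc1ccccc1 | intermediate
6 | but-3-en-1-ylmagnesium bromide | C=CCC[Mg]Br | starting material
7 | propyne | CC#C | starting material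
8 | but-3-en-1-ylcopper (in situ) | C=CCC[Cu] | intermediate
9 | [(1Z)-2-methylhexa-1,5-dien-1-yl]copper (in situ) | C=CCC/C(C)=C\[Cu] | intermediate
10 | (1Z)-1-iodo-2-methylhexa-1,5-diene | C=CCC/C(C)=C\I | intermediate
11 | [(1Z)-2-methylhexa-1,5-dien-1-yl]lithium (in situ) | C=CCC/C(C)=C\[Li] | intermediate
12 | (2Z)-3-methylhepta-2,6-dienal | C=CCC/C(C)=C\C=O | intermediate
13 | trichlorotitanium (Z)-enolate of 5 (in situ) | CC(C)/C=C(\O[Ti](Cl)(Cl)Cl)N1C(=S)SC[C@H]1Cc1ccccc1 | intermediate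
14 | (2R,3S,4Z)-1-[(4R)-4-benzyl-2-sulfanylidene-1,3-thiazolidin-3-yl]-3-hydroxy-5-methyl-2-(propan-2-yl)nona-4,8-dien-1-one | C=CCC/C(C)=C\[C@H](O)[C@@H](C(C)C)C(=O)N1C(=S)SC[C@H]1Cc1ccccc1 | intermediate
15 | (2R,3S,4Z)-1-[(4R)-4-benzyl-2-sulfanylidene-1,3-thiazolidin-3-yl]-3-{[tert-butyl(dimethyl)silyl]oxy}-5-methyl-2-(propan-2-yl)nona-4,8-dien-1-one | C=CCC/C(C)=C\[C@H](O[Si](C)(C)C(C)(C)C)[C@@H](C(C)C)C(=O)N1C(=S)SC[C@H]1Cc1ccccc1 | intermediate
16 | (2R,3S,4Z)-3-{[tert-butyl(dimethyl)silyl]oxy}-5-methyl-2-(propan-2-yl)nona-4,8-dienal | C=CCC/C(C)=C\[C@H](O[Si](C)(C)C(C)(C)C)[C@@H](C(C)C)C=O | intermediate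
17 | (2-methylprop-2-en-1-yl)magnesium chloride | CC(=C)C[Mg]Cl | starting material
18 | (+)-B-methoxydiisopinocampheylborane | COB([C@H]1C[C@H]2C[C@@H]([C@@H]1C)C2(C)C)[C@H]1C[C@H]2C[C@@H]([C@@H]1C)C2(C)C | starting material
19 | B-(2-methylprop-2-en-1-yl)diisopinocampheylborane (in situ) | CC(=C)CB([C@H]1C[C@H]2C[C@@H]([C@@H]1C)C2(C)C)[C@H]1C[C@H]2C[C@@H]([C@@H]1C)C2(C)C | intermediate
20 | (4R,5S,6S,7Z)-6-{[tert-butyl(dimethyl)silyl]oxy}-2,8-dimethyl-5-(propan-2-yl)dodeca-1,7,11-trien-4-ol | C=CCC/C(C)=C\[C@H](O[Si](C)(C)C(C)(C)C)[C@@H](C(C)C)[C@H](O)CC(C)=C | intermediate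
21 | 4-hydroxybenzoic acid | OC(=O)c1ccc(O)cc1 | starting material
22 | tert-butyl(dimethyl)silyl 4-{[tert-butyl(dimethyl)silyl]oxy}benzoate | CC(C)(C)[Si](C)(C)OC(=O)c1ccc(O[Si](C)(C)C(C)(C)C)cc1 | intermediate
23 | 4-{[tert-butyl(dimethyl)silyl]oxy}benzoic acid | OC(=O)c1ccc(O[Si](C)(C)C(C)(C)C)cc1 | intermediate
24 | 4-{[tert-butyl(dimethyl)silyl]oxy}benzoyl chloride | ClC(=O)c1ccc(O[Si](C)(C)C(C)(C)C)cc1 | intermediate
25 | (4R,5S,6S,7Z)-6-{[tert-butyl(dimethyl)silyl]oxy}-2,8-dimethyl-5-(propan-2-yl)dodeca-1,7,11-trien-4-yl 4-{[tert-butyl(dimethyl)silyl]oxy}benzoate | C=CCC/C(C)=C\[C@H](O[Si](C)(C)C(C)(C)C)[C@@H](C(C)C)[C@H](OC(=O)c1ccc(O[Si](C)(C)C(C)(C)C)cc1)CC(C)=C | intermediate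
26 | (1R,3Z,7Z,9S,10S)-9-{[tert-butyl(dimethyl)silyl]oxy}-3,7-dimethyl-10-(propan-2-yl)cyclodeca-3,7-dien-1-yl 4-{[tert-butyl(dimethyl)silyl]oxy}benzoate | C/C1=C/[C@H](O[Si](C)(C)C(C)(C)C)[C@@H](C(C)C)[C@H](OC(=O)c2ccc(O[Si](C)(C)C(C)(C)C)cc2)C/C(C)=C\CC1 | intermediate
27 | (1R,3Z,7Z,9S,10R)-9-hydroxy-3,7-dimethyl-10-(propan-2-yl)cyclodeca-3,7-dien-1-yl 4-hydroxybenzoate | C/C1=C/[C@H](O)[C@@H](C(C)C)[C@H](OC(=O)c2ccc(O)cc2)C/C(C)=C\CC1 | target

## Step count

Total step count: 14.
Longest linear sequence: 9 steps (steps 3, 4, 5, 6, 7, 8, 12, 13, 14; the branch through steps 1 and 2 is equally long).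

## Steps most likely to fail

**Step 13 (ring-closing metathesis).** Closing a ten-membered ring onto a 1,1-disubstituted alkene next to a bulky aroyloxy group may be slow and lose material to dimers. Fallback: change the order of ring closure and acylation. Setting out from 20, the smaller free alcohol is cyclised by metathesis at high dilution to the macrocyclic alcohol (1R,3Z,7Z,9S,10S)-9-{[tert-butyl(dimethyl)silyl]oxy}-3,7-dimethyl-10-(propan-2-yl)cyclodeca-3,7-dien-1-ol F1, which is then acylated with 24 (Et3N, DMAP, CH2Cl2) and so comes back to the route at 26.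

**Step 8 (methallylboration).** The aldehyde's own facial bias may be mismatched with the reagent and erode the ratio at the new carbinol centre. Fallback: replace the asymmetric C–C bond formation by addition, oxidation and asymmetric reduction. Setting out from 16, 17 is added directly (THF, −78 °C) to give (5S,6S,7Z)-6-{[tert-butyl(dimethyl)silyl]oxy}-2,8-dimethyl-5-(propan-2-yl)dodeca-1,7,11-trien-4-ol as a mixture of C4 epimers F2. Dess–Martin oxidation (NaHCO3-buffered) gives (5R,6S,7Z)-6-{[tert-butyl(dimethyl)silyl]oxy}-2,8-dimethyl-5-(propan-2-yl)dodeca-1,7,11-trien-4-one F3. Corey–Bakshi–Shibata reduction with (S)-2-methyl-CBS-oxazaborolidine and catecholborane at −78 °C, the branched C5 side acting as the large group, gives the 4R alcohol and comes back to the route at 20.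

**Step 5 (titanium aldol).** TiCl4 may isomerise the Z enal, and the β-branched acyl group may lower the syn selectivity. Fallback: a boron aldol on an oxazolidinone auxiliary with reductive release. Setting out from 4, acylation of commercial (4R)-4-benzyl-1,3-oxazolidin-2-one (n-BuLi, THF, −78 °C) gives (4R)-4-benzyl-3-(3-methylbutanoyl)-1,3-oxazolidin-2-one F4. Enolisation with Bu2BOTf/Et3N and addition of 12 at −78 °C gives the Evans syn adduct (4R)-4-benzyl-3-[(2R,3S,4Z)-3-hydroxy-5-methyl-2-(propan-2-yl)nona-4,8-dienoyl]-1,3-oxazolidin-2-one F5. TBSOTf/2,6-lutidine gives (4R)-4-benzyl-3-[(2R,3S,4Z)-3-{[tert-butyl(dimethyl)silyl]oxy}-5-methyl-2-(propan-2-yl)nona-4,8-dienoyl]-1,3-oxazolidin-2-one F6. LiBH4 (THF, MeOH, 0 °C) removes the auxiliary to give (2S,3S,4Z)-3-{[tert-butyl(dimethyl)silyl]oxy}-5-methyl-2-(propan-2-yl)nona-4,8-dien-1-ol F7, and Dess–Martin oxidation comes back to the route at 16.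

## Further compounds

F1 | step 13 | (1R,3Z,7Z,9S,10S)-9-{[tert-butyl(dimethyl)silyl]oxy}-3,7-dimethyl-10-(propan-2-yl)cyclodeca-3,7-dien-1-ol | C/C1=C/[C@H](O[Si](C)(C)C(C)(C)C)[C@@H](C(C)C)[C@H](O)C/C(C)=C\CC1
F2 | step 8 | (5S,6S,7Z)-6-{[tert-butyl(dimethyl)silyl]oxy}-2,8-dimethyl-5-(propan-2-yl)dodeca-1,7,11-trien-4-ol, mixture of C4 epimers | C=CCC/C(C)=C\[C@H](O[Si](C)(C)C(C)(C)C)[C@@H](C(C)C)C(O)CC(C)=C
F3 | step 8 | (5R,6S,7Z)-6-{[tert-butyl(dimethyl)silyl]oxy}-2,8-dimethyl-5-(propan-2-yl)dodeca-1,7,11-trien-4-one | C=CCC/C(C)=C\[C@H](O[Si](C)(C)C(C)(C)C)[C@@H](C(C)C)C(=O)CC(C)=C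
F4 | step 5 | (4R)-4-benzyl-3-(3-methylbutanoyl)-1,3-oxazolidin-2-one | CC(C)CC(=O)N1C(=O)OC[C@H]1Cc1ccccc1
F5 | step 5 | (4R)-4-benzyl-3-[(2R,3S,4Z)-3-hydroxy-5-methyl-2-(propan-2-yl)nona-4,8-dienoyl]-1,3-oxazolidin-2-one | C=CCC/C(C)=C\[C@H](O)[C@@H](C(C)C)C(=O)N1C(=O)OC[C@H]1Cc1ccccc1
F6 | step 5 | (4R)-4-benzyl-3-[(2R,3S,4Z)-3-{[tert-butyl(dimethyl)silyl]oxy}-5-methyl-2-(propan-2-yl)nona-4,8-dienoyl]-1,3-oxazolidin-2-one | C=CCC/C(C)=C\[C@H](O[Si](C)(C)C(C)(C)C)[C@@H](C(C)C)C(=O)N1C(=O)OC[C@H]1Cc1ccccc1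
F7 | step 5 | (2S,3S,4Z)-3-{[tert-butyl(dimethyl)silyl]oxy}-5-methyl-2-(propan-2-yl)nona-4,8-dien-1-ol | C=CCC/C(C)=C\[C@H](O[Si](C)(C)C(C)(C)C)[C@@H](C(C)C)CO
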